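## Retrosynthetic overview

1. Target ⇐ oxidative 1,3-transposition of a C7 isopropenyl carbinol to the (Z)-enal (last step); primary myristate by esterification (acid built from 1-octene and 6-bromohexanenitrile); C16 acetate.
2. C15–C16 ⇐ (E)-alkenylzinc from a C14≡C15 methyl alkyne (hydrozirconation) plus homogeranial (enyne carboalumination/oxirane), catalyst-controlled 16R.
3. C7 and C10 carbinols ⇐ isopropenyl, then methyl, addition to a 2,2,3-trisubstituted cyclohexane-1,4-dione.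
4. C6 and C11 ⇐ Cu-catalysed asymmetric conjugate addition of the oxypropyl chain to 2-methylcyclohex-2-ene-1,4-dione, then trans alkylation of the enolate with pent-3-ynyl triflate.
5. The only ring is made first, by one-carbon ring expansion (zinc-carbenoid 1,2-acyl shift) of 2-methylcyclopentane-1,3-dione.

Assumption: locants C1–C27 in the text are iridal locants (ring C6–C11; C6 bears the C5–C3 oxypropyl chain, C7 the C2/C1 enal unit, C10 the OH and a methyl, C11 a methyl and the C12–C24 chain with the C16 carbinol); the sense of induction of the two chiral catalysts is assigned by analogy with their standard substrates.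

## Route

Step 1
Reactants: 1 2-methylcyclopentane-1,3-dione
Product: 5 2-methylcyclohex-2-ene-1,4-dione, via ethylzinc enolate 2 (not isolated), via selenide 3 (not isolated), via selenoxide 4 (not isolated)
Conditions: Et2Zn (2.5 equiv), CH2I2 (2.5 equiv), CH2Cl2, 0 °C → rt; PhSeCl, −20 °C; 30% H2O2, 0 °C; used at once
Reagents that add atoms: diiodomethane ICI
Why: Proposed new method: the zinc enolate of 1 is C-alkylated by the Furukawa carbenoid EtZnCH2I to a homoenolate that closes onto the flanking ketone (bicyclo[3.1.0] cyclopropoxide) and fragments across the fusion bond, a net 1,2-acyl shift that gives the ring-expanded 1,4-dione enolate 2, which is selenenylated at the methyl-bearing carbon and unmasked by base-free syn-selenoxide elimination toward the more acidic C–H (avoiding aromatisation to the hydroquinone); the closest known chemistry is the Zercher zinc-carbenoid chain extension of β-keto esters and acyclic β-diketones with tandem oxidation–elimination, not yet shown as a ring expansion of a cyclic 2-alkyl-1,3-dione.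

Step 2
Reactants: 6 3-iodopropan-1-ol
Product: 7 tert-butyl(3-iodopropoxy)dimethylsilane
Conditions: TBSCl, imidazole, CH2Cl2, 0 °C → rt
Reagents that add atoms: tert-butyldimethylsilyl chloride CC(C)(C)[Si](C)(C)Cl
Why: Standard imidazole-assisted silylation of a primary alcohol, so that the chain oxygen survives the organometallic steps.

Step 3
Reactants: 8 pent-3-yn-1-ol
Product: 9 pent-3-yn-1-yl trifluoromethanesulfonate
Conditions: Tf2O, 2,6-lutidine, CH2Cl2, −78 → −40 °C; used cold and at once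
Reagents that add atoms: trifluoromethanesulfonic anhydride O=S(=O)(OS(=O)(=O)C(F)(F)F)C(F)(F)F
Why: O-Triflation of a primary alcohol with a hindered base gives the very reactive primary triflate needed to C-alkylate a zinc enolate faster than E2 loss to the enyne.

Step 4
Reactants: 5 2-methylcyclohex-2-ene-1,4-dione; 7 tert-butyl(3-iodopropoxy)dimethylsilane; 9 pent-3-yn-1-yl trifluoromethanesulfonate
Product: 12 (2S,3S)-3-[3-(tert-butyldimethylsilyloxy)propyl]-2-methyl-2-(pent-3-yn-1-yl)cyclohexane-1,4-dione, via dialkylzinc 10 (not isolated), via zinc enolate 11 (not isolated)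
Conditions: 7, Et2Zn (neat), CuI (0.3 mol%), 55 °C, then volatiles removed in vacuo; Cu(OTf)2 (3 mol%), (R,S,S)-Feringa phosphoramidite (6 mol%), toluene, −30 °C, 5; then 9, THF/DMPU, −30 → 0 °C
Reagents that add atoms: none
Why: Knochel iodine–zinc exchange gives the functionalised dialkylzinc, Feringa-type Cu/phosphoramidite asymmetric conjugate addition delivers it to the unsubstituted β-carbon C6 of the enedione (the (R,S,S) ligand is the antipode of the one that gives (S)-3-alkylcyclohexanones and sets 6S here, which becomes 6R in the target only through a CIP priority change), and the regiodefined zinc enolate is C-alkylated by the primary triflate anti to the new C6 chain, setting the quaternary C11 (S) trans as in three-component enone couplings.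

Step 5
Reactants: 12 (2S,3S)-3-[3-(tert-butyldimethylsilyloxy)propyl]-2-methyl-2-(pent-3-yn-1-yl)cyclohexane-1,4-dione; 13 isopropenylmagnesium bromide
Product: 16 tert-butyl{3-[(1S,2S,3S,6R)-2,3-dimethyl-2-(pent-3-yn-1-yl)-6-(prop-1-en-2-yl)-3,6-bis(trimethylsilyloxy)cyclohexyl]propoxy}dimethylsilane, via C7 magnesium alkoxide 14 (not isolated), via dialkoxide 15 (not isolated)
Conditions: CeCl3, THF, −78 °C, 13 (1.1 equiv); MeLi (3 equiv), −78 → −20 °C; TMSOTf, Et3N, −78 → 0 °C
Reagents that add atoms: methyllithium [Li]C; trimethylsilyl trifluoromethanesulfonate C[Si](C)(C)OS(=O)(=O)C(F)(F)F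
Why: Imamoto organocerium 1,2-additions suppress enolisation, the isopropenyl reagent taking the less hindered C7 carbonyl before the neopentyl C10 carbonyl, after which methylcerium attacks C10 axially, anti to the axial C11 methyl of the chair with both chains equatorial (10S, OH cis to the C11 methyl; the other trajectories are blocked by that axial methyl or by a syn-axial C6 chain), and both alkoxides are silylated in the same pot, the C7 centre (drawn for equatorial attack) being erased in step 14.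

Step 6
Reactants: 17 5-bromo-2-methylpent-2-ene; 18 lithium acetylide–ethylenediamine complex
Product: 19 6-methylhept-5-en-1-yne
Conditions: DMSO, 10 °C → rt
Reagents that add atoms: none
Why: SN2 alkylation of lithium acetylide by an unhindered primary homoallylic bromide in DMSO.

Step 7
Reactants: 19 6-methylhept-5-en-1-yne; 20 oxirane
Product: 23 (3E)-4,8-dimethylnona-3,7-dien-1-ol, via alkenylalane 21 (not isolated), via lithium alanate 22 (not isolated)
Conditions: Me3Al, Cp2ZrCl2 (20 mol%), CH2Cl2, 0 °C → rt; n-BuLi, THF/hexane, −78 °C; 20, −78 → 0 °C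
Reagents that add atoms: trimethylaluminium C[Al](C)C
Why: Negishi Zr-catalysed carboalumination adds methyl and aluminium syn across the terminal alkyne (methyl to the internal carbon) to give the (E)-alkenylalane, whose butyl ate complex opens oxirane with retention of alkene geometry.

Step 8
Reactants: 23 (3E)-4,8-dimethylnona-3,7-dien-1-ol
Product: 24 (3E)-4,8-dimethylnona-3,7-dienal
Conditions: Dess–Martin periodinane, NaHCO3, CH2Cl2, 0 °C; used crude
Reagents that add atoms: none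
Why: Buffered Dess–Martin oxidation gives the β,γ-unsaturated aldehyde without moving the double bond into conjugation.

Step 9
Reactants: 16 tert-butyl{3-[(1S,2S,3S,6R)-2,3-dimethyl-2-(pent-3-yn-1-yl)-6-(prop-1-en-2-yl)-3,6-bis(trimethylsilyloxy)cyclohexyl]propoxy}dimethylsilane; 24 (3E)-4,8-dimethylnona-3,7-dienal
Product: 28 (3E,5R,7E)-1-{(1S,2S,5R,6S)-6-[3-(tert-butyldimethylsilyloxy)propyl]-1,2-dimethyl-5-(prop-1-en-2-yl)-2,5-bis(trimethylsilyloxy)cyclohexyl}-4,8,12-trimethyltrideca-3,7,11-trien-5-yl acetate, via alkenylzirconocene 25 (not isolated), via alkenylzinc 26 (not isolated), via zinc alkoxide 27 (not isolated)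
Conditions: Cp2Zr(H)Cl (1.6 equiv), CH2Cl2, rt → 40 °C; Me2Zn, toluene, −65 °C; (−)-MIB (10 mol%), 24, −30 → 0 °C; Ac2O, DMAP, 0 °C → rt
Reagents that add atoms: acetic anhydride CC(=O)OC(C)=O
Why: syn-Hydrozirconation puts zirconium on the methyl-bearing alkyne carbon (the less hindered terminus after equilibration with excess Schwartz reagent), Zr-to-Zn transmetalation (Wipf protocol) and (−)-MIB-catalysed alkenylzinc addition to the Si face of the aldehyde (the topicity that gives (S)-1-phenylpropanol from benzaldehyde and diethylzinc) set 16R and the 14E alkene, and the zinc alkoxide is acetylated in the same pot.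

Step 10
Reactants: 28 the tris-silyl (16R)-acetate
Product: 29 (3E,5R,7E)-1-[(1S,2S,5R,6S)-2,5-dihydroxy-6-(3-hydroxypropyl)-1,2-dimethyl-5-(prop-1-en-2-yl)cyclohexyl]-4,8,12-trimethyltrideca-3,7,11-trien-5-yl acetate
Conditions: HF·pyridine, pyridine, THF, 0 °C → rt
Reagents that add atoms: none
Why: Fluoride cleavage of the primary TBS ether and both tertiary TMS ethers under pyridine-buffered conditions that leave the allylic acetate and the tertiary allylic alcohol untouched.

Step 11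
Reactants: 30 oct-1-ene; 31 6-bromohexanenitrile
Product: 33 tetradecanenitrile, via B-octyl-9-BBN 32 (not isolated)
Conditions: 9-BBN, THF, rt; Pd(OAc)2 (4 mol%), PCy3 (8 mol%), K3PO4·H2O, THF, rt
Reagents that add atoms: none
Why: anti-Markovnikov hydroboration with 9-BBN and Fu-type alkyl–alkyl Suzuki–Miyaura coupling (Pd/PCy3) of the primary bromide, which tolerates the nitrile.

Step 12
Reactants: 33 tetradecanenitrile
Product: 34 tetradecanoic acid
Conditions: H2SO4, H2O, AcOH, reflux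
Reagents that add atoms: water O
Why: Acid hydrolysis of the nitrile to the carboxylic acid.

Step 13
Reactants: 29 the triol acetate; 34 tetradecanoic acid
Product: 35 3-{(1S,2S,3S,6R)-2-[(3E,5R,7E)-5-acetoxy-4,8,12-trimethyltrideca-3,7,11-trien-1-yl]-3,6-dihydroxy-2,3-dimethyl-6-(prop-1-en-2-yl)cyclohexyl}propyl tetradecanoate
Conditions: EDC, DMAP (cat.), CH2Cl2, 0 °C → rt
Reagents that add atoms: none
Why: Steglich esterification (carbodiimide/DMAP) acylates only the primary alcohol, the two tertiary alcohols being unreactive.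

Step 14
Reactants: 35 the myristate diol
Product: 36 3-[(1R,2S,3S,6Z)-2-[(3E,5R,7E)-5-acetoxy-4,8,12-trimethyltrideca-3,7,11-trien-1-yl]-3-hydroxy-2,3-dimethyl-6-(1-oxopropan-2-ylidene)cyclohexyl]propyl tetradecanoate (CNP0184857.1)
Conditions: PCC, NaOAc, 4 Å MS, CH2Cl2, rt
Reagents that add atoms: pyridinium chlorochromate [O-][Cr](=O)(=O)Cl.c1cc[nH+]cc1
Why: Babler–Dauben oxidative transposition, in which the C7 chromate ester undergoes 1,3-transposition to the primary allylic chromate and collapses to the α-methyl enal, the rotamer with the vinylic methyl next to the C8 methylene (not the substituted C6) giving the 2Z geometry that is also the thermodynamic one (least A1,3 strain), while the C10 tertiary alcohol, both esters and the trisubstituted alkenes are inert.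

## Compound list

1 | 2-methylcyclopentane-1,3-dione | CC1C(=O)CCC1=O | starting material
2 | ethyl[(2-methyl-4-oxocyclohex-1-en-1-yl)oxy]zinc | CC[Zn]OC1=C(C)CC(=O)CC1 | intermediate
3 | 2-methyl-2-(phenylselanyl)cyclohexane-1,4-dione (racemic) | CC1([Se]c2ccccc2)CC(=O)CCC1=O | intermediate
4 | 2-methyl-2-(phenylseleninyl)cyclohexane-1,4-dione (racemic) | CC1([Se](=O)c2ccccc2)CC(=O)CCC1=O | intermediate
5 | 2-methylcyclohex-2-ene-1,4-dione | CC1=CC(=O)CCC1=O | intermediate
6 | 3-iodopropan-1-ol | OCCCI | starting material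
7 | tert-butyl(3-iodopropoxy)dimethylsilane | CC(C)(C)[Si](C)(C)OCCCI | intermediate
8 | pent-3-yn-1-ol | CC#CCCO | starting material
9 | pent-3-yn-1-yl trifluoromethanesulfonate | CC#CCCOS(=O)(=O)C(F)(F)F | intermediate
10 | bis[3-(tert-butyldimethylsilyloxy)propyl]zinc | CC(C)(C)[Si](C)(C)OCCC[Zn]CCCO[Si](C)(C)C(C)(C)C | intermediate
11 | [3-(tert-butyldimethylsilyloxy)propyl]{[(3S)-3-[3-(tert-butyldimethylsilyloxy)propyl]-2-methyl-4-oxocyclohex-1-en-1-yl]oxy}zinc | CC(C)(C)[Si](C)(C)OCCC[Zn]OC1=C(C)[C@H](CCCO[Si](C)(C)C(C)(C)C)C(=O)CC1 | intermediate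
12 | (2S,3S)-3-[3-(tert-butyldimethylsilyloxy)propyl]-2-methyl-2-(pent-3-yn-1-yl)cyclohexane-1,4-dione | CC(C)(C)[Si](C)(C)OCCC[C@@H]1C(=O)CCC(=O)[C@@]1(C)CCC#CC | intermediate
13 | isopropenylmagnesium bromide | CC(=C)[Mg]Br | starting material
14 | bromomagnesium (1R,2S,3S)-2-[3-(tert-butyldimethylsilyloxy)propyl]-3-methyl-4-oxo-3-(pent-3-yn-1-yl)-1-(prop-1-en-2-yl)cyclohexan-1-olate (C7 configuration as expected, inconsequential) | CC(C)(C)[Si](C)(C)OCCC[C@@H]1[C@@](O[Mg]Br)(C(C)=C)CCC(=O)[C@@]1(C)CCC#CC | intermediate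
15 | bromomagnesium lithium (1S,2S,3S,4R)-3-[3-(tert-butyldimethylsilyloxy)propyl]-1,2-dimethyl-2-(pent-3-yn-1-yl)-4-(prop-1-en-2-yl)cyclohexane-1,4-bis(olate) | CC(C)(C)[Si](C)(C)OCCC[C@@H]1[C@@](O[Mg]Br)(C(C)=C)CC[C@](C)(O[Li])[C@@]1(C)CCC#CC | intermediate
16 | tert-butyl{3-[(1S,2S,3S,6R)-2,3-dimethyl-2-(pent-3-yn-1-yl)-6-(prop-1-en-2-yl)-3,6-bis(trimethylsilyloxy)cyclohexyl]propoxy}dimethylsilane | CC(C)(C)[Si](C)(C)OCCC[C@@H]1[C@@](O[Si](C)(C)C)(C(C)=C)CC[C@](C)(O[Si](C)(C)C)[C@@]1(C)CCC#CC | intermediate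
17 | 5-bromo-2-methylpent-2-ene | CC(C)=CCCBr | starting material
18 | lithium acetylide–ethylenediamine complex | [Li]C#C.NCCN | starting material
19 | 6-methylhept-5-en-1-yne | CC(C)=CCCC#C | intermediate
20 | oxirane | C1CO1 | starting material
21 | [(1E)-2,6-dimethylhepta-1,5-dien-1-yl]dimethylalumane | CC(C)=CCC/C(C)=C/[Al](C)C | intermediate
22 | lithium butyl[(1E)-2,6-dimethylhepta-1,5-dien-1-yl]dimethylaluminate | CCCC[Al-](C)(C)/C=C(\C)CCC=C(C)C.[Li+] | intermediate
23 | (3E)-4,8-dimethylnona-3,7-dien-1-ol | CC(C)=CCC/C(C)=C/CCO | intermediate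
24 | (3E)-4,8-dimethylnona-3,7-dienal | CC(C)=CCC/C(C)=C/CC=O | intermediate
25 | chlorobis(cyclopentadienyl)[(2E)-5-{(1S,2S,5R,6S)-6-[3-(tert-butyldimethylsilyloxy)propyl]-1,2-dimethyl-5-(prop-1-en-2-yl)-2,5-bis(trimethylsilyloxy)cyclohexyl}pent-2-en-2-yl]zirconium | CC(C)(C)[Si](C)(C)OCCC[C@@H]1[C@@](O[Si](C)(C)C)(C(C)=C)CC[C@](C)(O[Si](C)(C)C)[C@@]1(C)CC/C=C(\C)[Zr](Cl)(C2C=CC=C2)C2C=CC=C2 | intermediate
26 | methyl[(2E)-5-{(1S,2S,5R,6S)-6-[3-(tert-butyldimethylsilyloxy)propyl]-1,2-dimethyl-5-(prop-1-en-2-yl)-2,5-bis(trimethylsilyloxy)cyclohexyl}pent-2-en-2-yl]zinc | CC(C)(C)[Si](C)(C)OCCC[C@@H]1[C@@](O[Si](C)(C)C)(C(C)=C)CC[C@](C)(O[Si](C)(C)C)[C@@]1(C)CC/C=C(\C)[Zn]C | intermediate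
27 | methylzinc (3E,5R,7E)-1-{(1S,2S,5R,6S)-6-[3-(tert-butyldimethylsilyloxy)propyl]-1,2-dimethyl-5-(prop-1-en-2-yl)-2,5-bis(trimethylsilyloxy)cyclohexyl}-4,8,12-trimethyltrideca-3,7,11-trien-5-olate | CC(C)(C)[Si](C)(C)OCCC[C@@H]1[C@@](O[Si](C)(C)C)(C(C)=C)CC[C@](C)(O[Si](C)(C)C)[C@@]1(C)CC/C=C(\C)[C@@H](C/C=C(\C)CCC=C(C)C)O[Zn]C | intermediate
28 | (3E,5R,7E)-1-{(1S,2S,5R,6S)-6-[3-(tert-butyldimethylsilyloxy)propyl]-1,2-dimethyl-5-(prop-1-en-2-yl)-2,5-bis(trimethylsilyloxy)cyclohexyl}-4,8,12-trimethyltrideca-3,7,11-trien-5-yl acetate | CC(C)(C)[Si](C)(C)OCCC[C@@H]1[C@@](O[Si](C)(C)C)(C(C)=C)CC[C@](C)(O[Si](C)(C)C)[C@@]1(C)CC/C=C(\C)[C@@H](C/C=C(\C)CCC=C(C)C)OC(C)=O | intermediate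
29 | (3E,5R,7E)-1-[(1S,2S,5R,6S)-2,5-dihydroxy-6-(3-hydroxypropyl)-1,2-dimethyl-5-(prop-1-en-2-yl)cyclohexyl]-4,8,12-trimethyltrideca-3,7,11-trien-5-yl acetate | OCCC[C@@H]1[C@@](O)(C(C)=C)CC[C@](C)(O)[C@@]1(C)CC/C=C(\C)[C@@H](C/C=C(\C)CCC=C(C)C)OC(C)=O | intermediate
30 | oct-1-ene | C=CCCCCCC | starting material
31 | 6-bromohexanenitrile | N#CCCCCCBr | starting material
32 | 9-octyl-9-borabicyclo[3.3.1]nonane | CCCCCCCCB1C2CCCC1CCC2 | intermediate
33 | tetradecanenitrile | CCCCCCCCCCCCCC#N | intermediate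
34 | tetradecanoic acid | CCCCCCCCCCCCCC(=O)O | intermediate
35 | 3-{(1S,2S,3S,6R)-2-[(3E,5R,7E)-5-acetoxy-4,8,12-trimethyltrideca-3,7,11-trien-1-yl]-3,6-dihydroxy-2,3-dimethyl-6-(prop-1-en-2-yl)cyclohexyl}propyl tetradecanoate | CCCCCCCCCCCCCC(=O)OCCC[C@@H]1[C@@](O)(C(C)=C)CC[C@](C)(O)[C@@]1(C)CC/C=C(\C)[C@@H](C/C=C(\C)CCC=C(C)C)OC(C)=O | intermediate
36 | 3-[(1R,2S,3S,6Z)-2-[(3E,5R,7E)-5-acetoxy-4,8,12-trimethyltrideca-3,7,11-trien-1-yl]-3-hydroxy-2,3-dimethyl-6-(1-oxopropan-2-ylidene)cyclohexyl]propyl tetradecanoate (iridal locants 2Z,6R,10S,11S,14E,16R,18E) | CCCCCCCCCCCCCC(=O)OCCC[C@@H]1/C(=C(/C)C=O)CC[C@](C)(O)[C@@]1(C)CC/C=C(\C)[C@@H](C/C=C(\C)CCC=C(C)C)OC(C)=O | target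

## Step count and risks

Total step count: 14. Longest linear sequence: 7 (steps 1, 4, 5, 9, 10, 13, 14; the branch through steps 6, 7, 8 is equally long).

Steps most likely to fail:

Step 1 (the proposed new ring expansion). Risks are a sluggish carbenoid reaction of the fully substituted, non-chelating cyclic enolate and aromatisation of 5 to methylhydroquinone. The fallback sets out from 1 and comes back at 5 using known chemistry: O-silylation of 1 (TMSCl, Et3N) gives 2-methyl-3-(trimethylsilyloxy)cyclopent-2-en-1-one F1; Furukawa cyclopropanation of this isolated silyl enol ether gives 1-methyl-5-(trimethylsilyloxy)bicyclo[3.1.0]hexan-2-one F2; Ito–Saegusa oxidative ring expansion (FeCl3, DMF, 0 °C) cleaves the fusion bond to 2-chloro-2-methylcyclohexane-1,4-dione F3; NaOAc in MeOH at rt then eliminates HCl to give 5.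

Step 4 (one-pot conjugate addition and alkylation). The risk is that the zinc enolate is too unreactive toward a non-activated sp3 electrophile, or that O-alkylation or elimination of the triflate wins. The fallback sets out from 5 (with 10 as in step 4) and comes back at 15. The conjugate addition is run as before, but 11 is quenched with TMSOTf to give the silyl enol ether tert-butyldimethyl{3-[(1S)-2-methyl-6-oxo-3-(trimethylsilyloxy)cyclohex-2-en-1-yl]propoxy}silane F4. An iminium-catalysed Mukaiyama–Michael addition to acrolein (imidazolidinone·TFA) gives 3-{(1S,2S)-2-[3-(tert-butyldimethylsilyloxy)propyl]-1-methyl-3,6-dioxocyclohexyl}propanal F5, again anti to the C6 chain. Ohira–Bestmann homologation (K2CO3, MeOH) gives (2S,3S)-2-(but-3-yn-1-yl)-3-[3-(tert-butyldimethylsilyloxy)propyl]-2-methylcyclohexane-1,4-dione F6. Under the step 5 protocol, 13 gives the C7 bromomagnesium alkoxide of the terminal alkyne F7 and excess MeLi gives the dialkoxide lithium acetylide F8. C-Methylation of the acetylide with MeI (DMPU, −20 °C) gives 15, which is silylated to 16 as in step 5.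

Step 9 (fragment union). Risks are imperfect regiocontrol in the hydrozirconation and modest enantioselectivity with an enolisable β,γ-unsaturated aldehyde. The fallback sets out from 16 and comes back at 28. Hydrozirconation as in step 9 (25) and iodinolysis give the (E)-vinyl iodide tert-butyl{3-[(1S,2S,3S,6R)-2-[(3E)-4-iodopent-3-en-1-yl]-2,3-dimethyl-6-(prop-1-en-2-yl)-3,6-bis(trimethylsilyloxy)cyclohexyl]propoxy}dimethylsilane F9. Nozaki–Hiyama–Kishi coupling with 24 (CrCl2, cat. NiCl2, DMSO/THF) gives the C16-epimeric allylic alcohols corresponding to 28 F10. Dess–Martin oxidation gives the C16 enone F11. (S)-Me-CBS/catecholborane reduction gives the (16R)-allylic alcohol F12 (the alkenyl group acts as the large substituent). Ac2O, pyridine and cat. DMAP then give 28.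

Further compounds
F1 | step 1 | 2-methyl-3-(trimethylsilyloxy)cyclopent-2-en-1-one | CC1=C(O[Si](C)(C)C)CCC1=O
F2 | step 1 | 1-methyl-5-(trimethylsilyloxy)bicyclo[3.1.0]hexan-2-one (racemic) | CC12CC1(O[Si](C)(C)C)CCC2=O
F3 | step 1 | 2-chloro-2-methylcyclohexane-1,4-dione (racemic) | CC1(Cl)CC(=O)CCC1=O
F4 | step 4 | tert-butyldimethyl{3-[(1S)-2-methyl-6-oxo-3-(trimethylsilyloxy)cyclohex-2-en-1-yl]propoxy}silane | C[Si](C)(C)OC1=C(C)[C@H](CCCO[Si](C)(C)C(C)(C)C)C(=O)CC1
F5 | step 4 | 3-{(1S,2S)-2-[3-(tert-butyldimethylsilyloxy)propyl]-1-methyl-3,6-dioxocyclohexyl}propanal | CC(C)(C)[Si](C)(C)OCCC[C@@H]1C(=O)CCC(=O)[C@@]1(C)CCC=O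
F6 | step 4 | (2S,3S)-2-(but-3-yn-1-yl)-3-[3-(tert-butyldimethylsilyloxy)propyl]-2-methylcyclohexane-1,4-dione | CC(C)(C)[Si](C)(C)OCCC[C@@H]1C(=O)CCC(=O)[C@@]1(C)CCC#C
F7 | step 4 | bromomagnesium (1R,2S,3S)-3-(but-3-yn-1-yl)-2-[3-(tert-butyldimethylsilyloxy)propyl]-3-methyl-4-oxo-1-(prop-1-en-2-yl)cyclohexan-1-olate | CC(C)(C)[Si](C)(C)OCCC[C@@H]1[C@@](O[Mg]Br)(C(C)=C)CCC(=O)[C@@]1(C)CCC#C
F8 | step 4 | C7-bromomagnesium C10-lithium dialkoxide lithium acetylide of (1S,2S,3S,4R)-2-(but-3-yn-1-yl)-3-[3-(tert-butyldimethylsilyloxy)propyl]-1,2-dimethyl-4-(prop-1-en-2-yl)cyclohexane-1,4-diol | CC(C)(C)[Si](C)(C)OCCC[C@@H]1[C@@](O[Mg]Br)(C(C)=C)CC[C@](C)(O[Li])[C@@]1(C)CCC#C[Li]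
F9 | step 9 | tert-butyl{3-[(1S,2S,3S,6R)-2-[(3E)-4-iodopent-3-en-1-yl]-2,3-dimethyl-6-(prop-1-en-2-yl)-3,6-bis(trimethylsilyloxy)cyclohexyl]propoxy}dimethylsilane | CC(C)(C)[Si](C)(C)OCCC[C@@H]1[C@@](O[Si](C)(C)C)(C(C)=C)CC[C@](C)(O[Si](C)(C)C)[C@@]1(C)CC/C=C(\C)I
F10 | step 9 | (3E,7E)-1-{(1S,2S,5R,6S)-6-[3-(tert-butyldimethylsilyloxy)propyl]-1,2-dimethyl-5-(prop-1-en-2-yl)-2,5-bis(trimethylsilyloxy)cyclohexyl}-4,8,12-trimethyltrideca-3,7,11-trien-5-ol (C5 epimers) | CC(C)(C)[Si](C)(C)OCCC[C@@H]1[C@@](O[Si](C)(C)C)(C(C)=C)CC[C@](C)(O[Si](C)(C)C)[C@@]1(C)CC/C=C(\C)C(O)C/C=C(\C)CCC=C(C)C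
F11 | step 9 | (3E,7E)-1-{(1S,2S,5R,6S)-6-[3-(tert-butyldimethylsilyloxy)propyl]-1,2-dimethyl-5-(prop-1-en-2-yl)-2,5-bis(trimethylsilyloxy)cyclohexyl}-4,8,12-trimethyltrideca-3,7,11-trien-5-one | CC(C)(C)[Si](C)(C)OCCC[C@@H]1[C@@](O[Si](C)(C)C)(C(C)=C)CC[C@](C)(O[Si](C)(C)C)[C@@]1(C)CC/C=C(\C)C(=O)C/C=C(\C)CCC=C(C)C
F12 | step 9 | (3E,5R,7E)-1-{(1S,2S,5R,6S)-6-[3-(tert-butyldimethylsilyloxy)propyl]-1,2-dimethyl-5-(prop-1-en-2-yl)-2,5-bis(trimethylsilyloxy)cyclohexyl}-4,8,12-trimethyltrideca-3,7,11-trien-5-ol | CC(C)(C)[Si](C)(C)OCCC[C@@H]1[C@@](O[Si](C)(C)C)(C(C)=C)CC[C@](C)(O[Si](C)(C)C)[C@@]1(C)CC/C=C(\C)[C@@H](C/C=C(\C)CCC=C(C)C)O
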